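(The earlier runs and the new flask are simulated on assumed constants; scatter was added.)

I read the tail first.

in all of them: starting material 27 mM; reagent 67.5 mM

| run | second substrate | remark | time |
|---|---|---|---|
| blue | 27 mM | the very flask that is asked about, followed so far |  |
| green | 18 mM | run made earlier |  |
| flask | 27.0 mM |  | 15 d |

- blue (time / d: target / %, starting material / %): 0.0417: 10.5, 83.0; 0.104: 19.0, 67.1; 0.250: 18.9, 51.8; 0.500: 13.8, 37.2; 1.25: 8.1, 19.3; 3.00: 3.5, 6.5
- green (time / d: target / %, starting material / %): 0.0556: 12.2, 78.3; 0.167: 22.1, 63.0; 0.417: 20.1, 49.3; 1.04: 11.7, 30.4; 2.50: 3.6, 16.3; 6.00: 1.2, 3.6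

(scatter of a reading: 1 percentage point)

- the best time, 15 d at the latest, for target
- the amount of target, in percent of the starting material charged, at that time
- the first time at which target reaches 9.9%, in the same percent

- steps that have been proposed: target -> over-reaction product; starting material + second substrate -> cross product; second substrate + reagent -> second product; starting material + reagent <-> target

Late in both runs target fell along with starting material, so I treated the reversible step as a quasi-equilibrium and reckoned with what it leaves free. P is target and A is starting material, in percent. The blue run's reading at 1.25 d gave:

ρ = P/A = 0.420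

φ = P/(P + A) = 0.296

Blue target read 19.0% and 18.9% at 0.104 d and 0.250 d, so I put the top midway, at 0.177 d. Between those readings S = P + A fell from 86.1% to 70.7%, and I took their geometric mean:

S = 78.0%

best ≈ φS = 23.1%

That stood above both blue readings. The weak link was ρ, one ratio with a scatter of 1 percentage point on P. Both runs carried 67.5 mM of reagent, so I pooled the 5 readings from 1.04 d on:

ρ = 0.369

φ = 0.270

best ≈ φS = 21.0%

I call φ the bound share: the part of S standing as target at a given reagent level.

The forecast, “The target rises quickly, then decays”, gave 20.5% at 0.16 d, and 0.97 h for the first time. Mine stood later and higher.

The blue flask gave 19.9% at 0.176 d, and 0.808 h for the first time, so the forecast's first time was 1.20 times too high.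

    target → over-reaction product (k = 0.0470 h⁻¹)
    starting material + second substrate → cross product (k = 2.80 L mol⁻¹ h⁻¹)
    second substrate + reagent → second product (k = 0.0920 L mol⁻¹ h⁻¹)
    starting material + reagent ⇌ target (K = 6.50 L mol⁻¹, k = 2.40 L mol⁻¹ h⁻¹)

With the other concentrations as charged, the half-life of starting material by the forward making of target alone, the way back not counted, was 0.18 d, about half the 0.38 d by its loss to cross product alone. At the best time the blue flask held S = 76.6%, and φ of that was 20.7%.

For a neighbour flask charged with 170 mM of reagent, the other charges held, I scaled ρ by the charged reagent to 0.930, so φ came to 0.482 and, taking over the S of the blue flask as an assumption, my estimate of the best was 36.9%. The computed best of that neighbour flask was 38.5%.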